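**Plan**

- Ring atoms: O1, C2 (aryl-bearing), C3, C4 (carbinol), C5, C6 (arylethyl-bearing). Retrosynthetic cuts, in order: the four O–benzyl bonds; C4–H (alcohol back to ketone); the ring at C3–C4 and O1–C6; then C5=C6 of the enoyl partner and C2–C3 of the chlorohydrin partner.
- Forward: aryl piece A (steps 1–3) and side-chain piece B (steps 4–6) are made separately. Step 7 joins them by C-acylation (C3–C4) and closes the only new ring by 6-endo oxa-Michael addition (O1–C6) in the same flask. Ketone reduction and hydrogenolysis finish.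
- Enabling feature: in the oxane ring the oxygenated C4 lies 1,3 to the ether carbon C6 and next to C3. At the ketone level C4–C5=C6 is therefore an enone that accepts O1 at C6, and C4 is an acyl carbon that accepts C3. O1 and C3 both sit on benzylic C2 and are delivered together as a β-oxido alkyllithium from one chlorohydrin.
- Stereochemistry: C2 is set by catalytic asymmetric transfer hydrogenation (step 3). C6 is relayed from C2 in the reversible ring closure (2,6-cis, both equatorial). C4 is relayed from that chair by equatorial hydride delivery (axial OH).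
- Helpers: chloride (organolithium precursor), N-methoxy-N-methylamide (acyl activation), C4 ketone level and benzyl ethers; all are removed in steps 7–9.

Key step: step 7

Remark: the transfer hydrogenation of step 3 is assumed to follow the facial preference known for aryl methyl ketones, so the (S,S)-ligand should give the (R)-chlorohydrin (CH2Cl outranks aryl in the descriptor); otherwise the (R,R)-ligand is used.

**Route**

Step 1
Reactants: 1 methyl 3,4-dihydroxy-5-methoxybenzoate
Product: 2 methyl 3,4-bis(benzyloxy)-5-methoxybenzoate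
Conditions: BnBr, K2CO3, DMF, 60 °C
Reagents that add atoms: benzyl bromide, BrCc1ccccc1
Why: Williamson etherification of both phenols with a carbonate base; the methyl ester and the aryl methyl ether are inert and no stereocentre is present.

Step 2
Reactants: 2 methyl 3,4-bis(benzyloxy)-5-methoxybenzoate
Product: 3 1-[3,4-bis(benzyloxy)-5-methoxyphenyl]-2-chloroethan-1-one
Conditions: ICH2Cl, MeLi·LiBr, THF, −78 °C; then AcOH
Reagents that add atoms: chloroiodomethane, ClCI
Why: Chloromethyllithium, formed by iodine–lithium exchange in the presence of the ester, adds to the ester carbonyl, and the tetrahedral lithium hemiketal should persist at −78 °C until the acidic quench, so the ester is homologated to the chloromethyl ketone without a second addition (nucleophilic acyl substitution by a lithium carbenoid).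

Step 3
Reactants: 3 1-[3,4-bis(benzyloxy)-5-methoxyphenyl]-2-chloroethan-1-one
Product: 4 (R)-1-[3,4-bis(benzyloxy)-5-methoxyphenyl]-2-chloroethan-1-ol
Conditions: RuCl(p-cymene)[(S,S)-TsDPEN] (1 mol%), HCO2H/Et3N (5:2), DMF, 25 °C
Reagents that add atoms: none
Why: Noyori–Ikariya asymmetric transfer hydrogenation; the bifunctional Ru–H/N–H catalyst delivers hydride to one enantioface of the aryl ketone (aryl/η6-arene CH–π contact) and sets C2, while the α-chloride and the benzyl ethers should be untouched.

Step 4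
Reactants: 5 3-(3,4-dihydroxyphenyl)propanoic acid
Product: 6 benzyl 3-[3,4-bis(benzyloxy)phenyl]propanoate
Conditions: BnBr, K2CO3, DMF, 60 °C
Reagents that add atoms: benzyl bromide, BrCc1ccccc1
Why: Williamson etherification of the catechol and O-alkylation of the carboxylate in one pot; no stereocentre is present.

Step 5
Reactants: 6 benzyl 3-[3,4-bis(benzyloxy)phenyl]propanoate
Product: 7 3-[3,4-bis(benzyloxy)phenyl]propanal
Conditions: i-Bu2AlH (1.1 equiv), CH2Cl2, −78 °C; aqueous potassium sodium tartrate
Reagents that add atoms: none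
Why: Partial ester reduction with one equivalent of i-Bu2AlH; the aluminium hemiacetal is stable at −78 °C and releases the aldehyde only on work-up, and aryl benzyl ethers are inert.

Step 6
Reactants: 7 3-[3,4-bis(benzyloxy)phenyl]propanal
Product: 8 (E)-5-[3,4-bis(benzyloxy)phenyl]-N-methoxy-N-methylpent-2-enamide
Conditions: (EtO)2P(O)CH2C(O)N(OMe)Me, NaH, THF, 0 → 25 °C
Reagents that add atoms: diethyl {2-[methoxy(methyl)amino]-2-oxoethyl}phosphonate, CCOP(=O)(OCC)CC(=O)N(C)OC
Why: Horner–Wadsworth–Emmons olefination with a stabilised amide phosphonate should give the (E)-enamide through the thermodynamically favoured oxaphosphetane; no stereocentre is formed.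

Step 7
Reactants: 4 (R)-1-[3,4-bis(benzyloxy)-5-methoxyphenyl]-2-chloroethan-1-ol; 8 (E)-5-[3,4-bis(benzyloxy)phenyl]-N-methoxy-N-methylpent-2-enamide
Product: 11 (2S,6S)-2-[3,4-bis(benzyloxy)-5-methoxyphenyl]-6-{2-[3,4-bis(benzyloxy)phenyl]ethyl}tetrahydro-4H-pyran-4-one, via dilithio alkoxide 9 (not isolated), via hydroxy enone 10 (not isolated)
Conditions: n-BuLi (1 equiv), THF, −78 °C; LiC10H8 (lithium naphthalenide, 2 equiv), −78 °C; 8, −78 °C; then 1 M HCl (aq), 0 → 25 °C
Reagents that add atoms: none
Why: Deprotonation of 4 and two-electron reductive lithiation of its C–Cl bond by LiC10H8 give the β-oxido alkyllithium 9, which should persist at −78 °C because lithium oxide is a poor leaving group; its carbanion C3 adds 1,2 to the Weinreb amide 8 and forms the C3–C4 bond as a chelated tetrahedral adduct that cannot add a second time. Aqueous HCl collapses this adduct to the β-hydroxy enone 10, holds the liberated MeNHOMe as its salt, and catalyses the 6-endo-trig oxa-Michael addition of the C2 hydroxyl to C6, which forms the O1–C6 bond and closes the oxane ring. The closest known reaction types are the trapping of chlorohydrin-derived β-lithio alkoxides with carbonyl electrophiles, enone synthesis from alkyllithiums and unsaturated Weinreb amides, and the acid-catalysed cyclisation of aldol-derived β-hydroxy enones to 2,6-cis-tetrahydropyran-4-ones. The new stereocentre C6 is set by C2 under substrate control: a chair-like transition state with aryl and side chain both equatorial, together with the reversibility of the conjugate addition, should funnel both enone faces (and any Z-enone) into the 2,6-cis ketone, while no bond to C2 is broken. The step needs chemoselective electron transfer (C–Cl before the aryl benzyl ethers, secured by −78 °C and no excess of arenide) and 1,2- over 1,4-addition (secured by the hard primary alkyllithium and the amide chelate).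

Step 8
Reactants: 11 (2S,6S)-2-[3,4-bis(benzyloxy)-5-methoxyphenyl]-6-{2-[3,4-bis(benzyloxy)phenyl]ethyl}tetrahydro-4H-pyran-4-one
Product: 12 (2S,4S,6S)-2-[3,4-bis(benzyloxy)-5-methoxyphenyl]-6-{2-[3,4-bis(benzyloxy)phenyl]ethyl}tetrahydro-2H-pyran-4-ol
Conditions: LiBH(s-Bu)3, THF, −78 °C; then H2O
Reagents that add atoms: none
Why: Ketone reduction with a hindered trialkylborohydride; the bulky hydride should attack the 2,6-diequatorial chair from the equatorial direction (steric approach control) and give the axial (4S) alcohol, trans to both ring substituents.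

Step 9
Reactants: 12 (2S,4S,6S)-2-[3,4-bis(benzyloxy)-5-methoxyphenyl]-6-{2-[3,4-bis(benzyloxy)phenyl]ethyl}tetrahydro-2H-pyran-4-ol
Product: 13 (2S,4S,6S)-2-(3,4-dihydroxy-5-methoxyphenyl)-6-[2-(3,4-dihydroxyphenyl)ethyl]tetrahydro-2H-pyran-4-ol
Conditions: H2 (1 atm), Pd/C, EtOAc/MeOH, 25 °C
Reagents that add atoms: none
Why: Catalytic hydrogenolysis should cleave the four aryl benzyl ethers much faster than the cyclic benzylic C2–O1 ether under one atmosphere of hydrogen, and no stereocentre is touched.

**Compound list**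

1 | methyl 3,4-dihydroxy-5-methoxybenzoate | COC(=O)c1cc(OC)c(O)c(O)c1 | starting material
2 | methyl 3,4-bis(benzyloxy)-5-methoxybenzoate | COC(=O)c1cc(OC)c(OCc2ccccc2)c(OCc2ccccc2)c1 | intermediate
3 | 1-[3,4-bis(benzyloxy)-5-methoxyphenyl]-2-chloroethan-1-one | O=C(CCl)c1cc(OC)c(OCc2ccccc2)c(OCc2ccccc2)c1 | intermediate
4 | (R)-1-[3,4-bis(benzyloxy)-5-methoxyphenyl]-2-chloroethan-1-ol | O[C@@H](CCl)c1cc(OC)c(OCc2ccccc2)c(OCc2ccccc2)c1 | intermediate
5 | 3-(3,4-dihydroxyphenyl)propanoic acid | OC(=O)CCc1ccc(O)c(O)c1 | starting material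
6 | benzyl 3-[3,4-bis(benzyloxy)phenyl]propanoate | O=C(CCc1ccc(OCc2ccccc2)c(OCc2ccccc2)c1)OCc1ccccc1 | intermediate
7 | 3-[3,4-bis(benzyloxy)phenyl]propanal | O=CCCc1ccc(OCc2ccccc2)c(OCc2ccccc2)c1 | intermediate
8 | (E)-5-[3,4-bis(benzyloxy)phenyl]-N-methoxy-N-methylpent-2-enamide | CON(C)C(=O)/C=C/CCc1ccc(OCc2ccccc2)c(OCc2ccccc2)c1 | intermediate
9 | lithium (S)-1-[3,4-bis(benzyloxy)-5-methoxyphenyl]-2-lithioethan-1-olate (dilithio alkoxide) | [Li]C[C@H](O[Li])c1cc(OC)c(OCc2ccccc2)c(OCc2ccccc2)c1 | intermediate
10 | (S,E)-1-[3,4-bis(benzyloxy)-5-methoxyphenyl]-7-[3,4-bis(benzyloxy)phenyl]-1-hydroxyhept-4-en-3-one (hydroxy enone) | O[C@@H](CC(=O)/C=C/CCc1ccc(OCc2ccccc2)c(OCc2ccccc2)c1)c1cc(OC)c(OCc2ccccc2)c(OCc2ccccc2)c1 | intermediate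
11 | (2S,6S)-2-[3,4-bis(benzyloxy)-5-methoxyphenyl]-6-{2-[3,4-bis(benzyloxy)phenyl]ethyl}tetrahydro-4H-pyran-4-one | COc1cc([C@@H]2CC(=O)C[C@H](CCc3ccc(OCc4ccccc4)c(OCc4ccccc4)c3)O2)cc(OCc2ccccc2)c1OCc1ccccc1 | intermediate
12 | (2S,4S,6S)-2-[3,4-bis(benzyloxy)-5-methoxyphenyl]-6-{2-[3,4-bis(benzyloxy)phenyl]ethyl}tetrahydro-2H-pyran-4-ol | COc1cc([C@@H]2C[C@@H](O)C[C@H](CCc3ccc(OCc4ccccc4)c(OCc4ccccc4)c3)O2)cc(OCc2ccccc2)c1OCc1ccccc1 | intermediate
13 | (2S,4S,6S)-2-(3,4-dihydroxy-5-methoxyphenyl)-6-[2-(3,4-dihydroxyphenyl)ethyl]tetrahydro-2H-pyran-4-ol (2,6-cis, axial 4-OH) | COc1cc([C@@H]2C[C@@H](O)C[C@H](CCc3ccc(O)c(O)c3)O2)cc(O)c1O | target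

**Step count and risks**

Total steps: 9. Longest linear sequence: 6 steps (1, 2, 3, 7, 8, 9 or 4, 5, 6, 7, 8, 9).

Steps most likely to fail:

Step 7 (key step). Several processes could take the material away:
- β-elimination of lithium oxide from 9 to the styrene;
- electron transfer from the arenide to the aryl benzyl ethers;
- γ-deprotonation of 8 by the basic organolithium;
- acid-promoted dehydration of 10 before it cyclises.

The fallback is the aldol/oxa-Michael alternative, in which C2–C3 is made in place of C3–C4. It sets out from 8 and 2 and comes back to the route at 10 and then 11. MeMgBr (THF, 0 °C) should convert 8 into (E)-6-[3,4-bis(benzyloxy)phenyl]hex-3-en-2-one F1. LiAlH4 should reduce 2 to [3,4-bis(benzyloxy)-5-methoxyphenyl]methanol F2, and MnO2 should oxidise this to 3,4-bis(benzyloxy)-5-methoxybenzaldehyde F3. The diisopinocampheylboron enolate of F1 (Ipc2BCl, Et3N, Et2O, −78 °C; the pinene antipode that gives the (S)-carbinol) is then added to F3 to give 10. Compound 10 is isolated here and closed to 11 with Amberlyst-15 in CH2Cl2.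

Step 2. The carbenoid may decompose by α-elimination, or the tetrahedral adduct may collapse early so that the ketone takes up a second carbenoid and ends as an epoxide. The fallback replaces carbenoid homologation by enolate chlorination; it sets out from 2 and comes back at 3. LiOH (THF/H2O) should give 3,4-bis(benzyloxy)-5-methoxybenzoic acid F4. MeLi (2.2 equiv, THF, 0 °C) should convert it into 1-[3,4-bis(benzyloxy)-5-methoxyphenyl]ethan-1-one F5. LiN(SiMe3)2 and Me3SiCl (THF, −78 °C) should give ({1-[3,4-bis(benzyloxy)-5-methoxyphenyl]ethenyl}oxy)trimethylsilane F6, and N-chlorosuccinimide (THF, 0 °C) should then give 3.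

Step 8. Equatorial hydride attack may not be selective enough, so that the equatorial (4R) alcohol is carried along. The fallback is reduction to the other epimer followed by inversion; it sets out from 11 and comes back at 12. NaBH4 (MeOH, −20 °C) should give, by axial attack, the all-cis alcohol (2S,4R,6S)-2-[3,4-bis(benzyloxy)-5-methoxyphenyl]-6-{2-[3,4-bis(benzyloxy)phenyl]ethyl}tetrahydro-2H-pyran-4-ol F7. A Mitsunobu reaction (4-nitrobenzoic acid, PPh3, diisopropyl azodicarboxylate, THF) should invert C4 to (2S,4S,6S)-2-[3,4-bis(benzyloxy)-5-methoxyphenyl]-6-{2-[3,4-bis(benzyloxy)phenyl]ethyl}tetrahydro-2H-pyran-4-yl 4-nitrobenzoate F8. K2CO3 in MeOH should then release 12.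

Further compounds
F1 | step 7 | (E)-6-[3,4-bis(benzyloxy)phenyl]hex-3-en-2-one | CC(=O)/C=C/CCc1ccc(OCc2ccccc2)c(OCc2ccccc2)c1
F2 | step 7 | [3,4-bis(benzyloxy)-5-methoxyphenyl]methanol | COc1cc(CO)cc(OCc2ccccc2)c1OCc1ccccc1
F3 | step 7 | 3,4-bis(benzyloxy)-5-methoxybenzaldehyde | COc1cc(C=O)cc(OCc2ccccc2)c1OCc1ccccc1
F4 | step 2 | 3,4-bis(benzyloxy)-5-methoxybenzoic acid | COc1cc(C(=O)O)cc(OCc2ccccc2)c1OCc1ccccc1
F5 | step 2 | 1-[3,4-bis(benzyloxy)-5-methoxyphenyl]ethan-1-one | COc1cc(C(C)=O)cc(OCc2ccccc2)c1OCc1ccccc1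
F6 | step 2 | ({1-[3,4-bis(benzyloxy)-5-methoxyphenyl]ethenyl}oxy)trimethylsilane | COc1cc(C(=C)O[Si](C)(C)C)cc(OCc2ccccc2)c1OCc1ccccc1
F7 | step 8 | (2S,4R,6S)-2-[3,4-bis(benzyloxy)-5-methoxyphenyl]-6-{2-[3,4-bis(benzyloxy)phenyl]ethyl}tetrahydro-2H-pyran-4-ol | COc1cc([C@@H]2C[C@H](O)C[C@H](CCc3ccc(OCc4ccccc4)c(OCc4ccccc4)c3)O2)cc(OCc2ccccc2)c1OCc1ccccc1
F8 | step 8 | (2S,4S,6S)-2-[3,4-bis(benzyloxy)-5-methoxyphenyl]-6-{2-[3,4-bis(benzyloxy)phenyl]ethyl}tetrahydro-2H-pyran-4-yl 4-nitrobenzoate | COc1cc([C@@H]2C[C@@H](OC(=O)c3ccc(cc3)[N+](=O)[O-])C[C@H](CCc3ccc(OCc4ccccc4)c(OCc4ccccc4)c3)O2)cc(OCc2ccccc2)c1OCc1ccccc1
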